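The stirred vessels below take the same charge of substrate and coupling partner and differ in when it goes in and how hot it is.

| flask | substrate | coupling partner | time | remark | temperature |
|---|---|---|---|---|---|
| north-west | 0.32 M | 0.600 equiv | 40 h | everything together at the start at 80 °C, warmed to 110 °C at 15 h |  |
| north | 0.32 M (in portions, 4, over 15 h) | 0.600 equiv | 40 h | first portion at the start, last at 15 h | 110 °C |
| south-east | 0.32 M (fed, over 15 h) | 0.600 equiv | 40 h | the addition at 80 °C, then warmed to 110 °C; the feed brings no volume worth counting |  |
| south-west | 0.32 M | 0.600 equiv | 40 h | everything together at the start | 110 °C |
| north-east | 0.32 M | 0.600 equiv (fed, over 1.5 h) | 40 h | all else is in the flask from the start; the feed brings no volume worth counting | 110 °C |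
| west | 0.32 M | 0.600 equiv (fed, over 15 h) | 40 h | all else is in the flask from the start; the feed brings no volume worth counting | 110 °C |

    substrate + coupling partner → target, rate k1*[substrate]^0.5*[coupling partner]^0.5 (k1 = 4.77 × 10⁻⁵ s⁻¹, Ea1 = 113 kJ mol⁻¹)
    coupling partner + target → over-reaction product (k2 = 9.81 × 10⁻⁴ M⁻¹ s⁻¹, Ea2 = 90.0 kJ mol⁻¹)
    crystals ⇌ target, rate k3*(cs3 - [target]) while solid is left; crystals form when [target] > cs3 (cs3 = 0.16 M, k3 = 0.00243 s⁻¹)
    2 substrate → homo dimer (k4 = 4.60 × 10⁻⁸ M⁻¹ s⁻¹, Ea4 = 102 kJ mol⁻¹)
    (constants at 110 °C)

- percentages count the substrate that a species holds: one homo dimer counts as two
- target is meant together with its crystals
- a step written with two of one species runs at k times the square of its concentration and takes two of it each time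
- solid, in amounts per volume of the solution: crystals
- the list of constants is for 110 °C, to be carried to other temperatures by the activation energies

* which flask leads in amount of over-reaction product, in percent of the substrate charged ("all alike" within 1.5 percentage points) (north-west / north / south-east / south-west / north-east / west / all alike)
* how much over-reaction product is there at the end, in percent of the substrate charged: north-west
* how much over-reaction product is there at the end, in percent of the substrate charged: north
* how much over-reaction product is there at the end, in percent of the substrate charged: south-east
* how much over-reaction product is there at the end, in percent of the substrate charged: south-west
* how much over-reaction product is there at the end, in percent of the substrate charged: north-east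
* how much over-reaction product is there at the end, in percent of the substrate charged: west

*What do you count in?* Fractions of the charge. Let a be the fraction of substrate left, b the fraction of its own charge of coupling partner left, and x and y the fractions of the substrate charged that stand as target and as over-reaction product.

*Can you drop anything?* The homo dimer, for the reckoning: its first half-life by its own step is 9440 h, far longer than the 40 h run.

*What does the partner buy?* It is the limiting reagent at 0.600 equiv. One partner makes a target and a second turns that target over, so at b = zero, x + 2y equals the equivalents charged.

*So what about y?* At b = zero the balance ties it to x. Dividing the second step's rate by the first gives x over a fixed share, times the square root of b/a. That fixed share is the crossover share 19.6%: the fraction of the charge standing as target at which, with a and b both at one, the second step takes partner as fast as the first. For other a and b, multiply it by the square root of a/b. Target stops climbing at that level. I drop the crystals for the reckoning too, because their solubility of 50.0% of the charge stands above the crossover share.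

*Then south-west?* Target climbs to about the crossover share, and the balance gives y near 20.2%.

*But b falls, so the crossover moves up. Doesn't your x sit low?* It does, so I hold that figure as the high side for south-west.

*And north?* Its first portion gives a = one quarter, so the crossover starts at 9.81%, half of the share. With two portions in as a middle value it is 13.9%, so y is near 23.1%, above my south-west figure, and north is the flask I name. West takes its partner over 15 h, and for it and for the flasks that start cold I carry no number.

The forecast also names north, with 18.2% for north-west, 21.6% for north, 18.2% for south-east, 17.8% for south-west, 17.8% for north-east and 15% for west. My north figure stands above its value for north, and my south-west figure above its value for south-west. Its ground is that “portionwise substrate starves step 1 and leaves partner exposed to target”.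

The flasks give north in the lead: 21.7% there, against 18.1% for north-west, 18.0% for south-east, 17.9% for south-west, 17.8% for north-east and 13.4% for west. In north, the partner stands at 0% of its own charge at 15.0 h, just before the last portion, and substrate ends at 62%. North's target ends at 16.7%, above the two-portion crossover of 13.9%. The neighbour of west with 0.13 M of substrate has a crossover share of 48.3%, which puts y at 5.85%, and that flask holds 43.1% target and 8.43% over-reaction product.

The numbers of this flask stand for no real mixture, and the outcome is calculated.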